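**Retrosynthetic overview**
1. Last cut: hydrogenolysis of 18 frees the ring C acid (benzyl ester) and the O3/O4 catechol of ring A (diphenylmethylene ketal).
2. Ester between the ring A carboxyl and O4 of ring B: the acid chloride of 16 acylates the one phenol of benzyl lecanorate 10 that is not hydrogen-bonded to a carbonyl.
3. Key cut: ring B is an orsellinoyl unit (C1 to C6, the carboxyl carbon and the 6-methyl make a C8 3,5,7-trioxooctanoyl chain) joined by its carboxyl to O4 of ring C. The acyl C–O4 bond and the ring B C1–C6 bond are made together from acylketene 8 (from diketo-dioxinone 5) and phenol 7.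
4. 5 comes from 2,2,6-trimethyl-dioxinone 1 by two acetylations; 16 from symmetric 5-methylpyrogallol 11 (ketal, ortho-formylation, O-methylation, Pinnick oxidation); 7 from orsellinic acid 6.
5. Ring order: rings C and A are bought as arenes, the dioxole protecting ring is closed in step 5, and ring B is the only carbocycle built (step 4).

Key step: step 4

Assumption: the target has no stereocentre, and phenols ortho to an ester carbonyl are taken to be hydrogen-bonded and therefore the least nucleophilic, as in established depside chemistry.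

**Step 1**
Reactants: 1 2,2,6-trimethyl-4H-1,3-dioxin-4-one
Product: 3 2,2-dimethyl-6-(2-oxopropyl)-4H-1,3-dioxin-4-one, via lithium dienolate 2 (not isolated)
Conditions: 1 (2 equiv), LiN(SiMe3)2 (2 equiv), THF, −78 °C; AcCl (1 equiv), −78 to 0 °C; 1 M HCl
Reagents that add atoms: acetyl chloride CC(=O)Cl
Why: Deprotonation of the 6-methyl group gives the vinylogous ester dienolate, which should be C-acylated at its terminal carbon (vinylogous Claisen acylation), the second equivalent of dienolate taking up the acidic proton of the product.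

**Step 2**
Reactants: 3 2,2-dimethyl-6-(2-oxopropyl)-4H-1,3-dioxin-4-one
Product: 5 6-(2,4-dioxopentyl)-2,2-dimethyl-4H-1,3-dioxin-4-one, via dilithium dienolate 4 (not isolated)
Conditions: LiN(iPr)2 (2.2 equiv), THF, −78 °C; MeC(O)N(OMe)Me, −78 to −10 °C; 1 M HCl
Reagents that add atoms: N-methoxy-N-methylacetamide CC(=O)N(C)OC
Why: The dianion should react at its last-formed, most nucleophilic terminal carbon (Harris-type dianion Claisen condensation), and the chelated tetrahedral adduct of the Weinreb amide prevents a second addition.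

**Step 3**
Reactants: 6 orsellinic acid (2,4-dihydroxy-6-methylbenzoic acid)
Product: 7 benzyl orsellinate (benzyl 2,4-dihydroxy-6-methylbenzoate)
Conditions: BnBr, KHCO3, DMF, rt
Reagents that add atoms: benzyl bromide BrCc1ccccc1
Why: SN2 O-alkylation of the carboxylate; hydrogencarbonate is too weak a base to ionize the phenols, so they should stay free.

**Step 4**
Reactants: 5 6-(2,4-dioxopentyl)-2,2-dimethyl-4H-1,3-dioxin-4-one; 7 benzyl orsellinate
Product: 10 benzyl lecanorate (benzyl 4-[(2,4-dihydroxy-6-methylbenzoyl)oxy]-2-hydroxy-6-methylbenzoate), via acylketene 8 (not isolated), via aryl triketo ester 9 (not isolated)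
Conditions: 7 (2 equiv), PhMe, 110 °C, slow addition of 5; then Et3N, CH2Cl2, 0 °C to rt; then HCl (4 M in dioxane), rt
Reagents that add atoms: none
Why: Proposed new method: heating 5 expels acetone by a retro-hetero-Diels–Alder reaction to give acylketene 8, the free O4–H of 7 adds to the ketene carbon to give aryl 3,5,7-trioxooctanoate 9, Et3N then triggers attack of chain C2 on the C7 methyl ketone, and acid-assisted loss of water with enolization of the C3 and C5 carbonyls aromatizes ring B. The closest known reaction type is the capture of diketo-dioxinone-derived acylketenes by aliphatic alcohols followed by aldol aromatization to resorcylate esters, together with the acetoacetylation of phenols by 2,2,6-trimethyl-dioxinone; new here is that the ketene acceptor is a phenol, so that the triketo intermediate is an aryl ester. Ring B closes in a 6-(enolendo)-exo-trig aldol mode (C2 enolate onto the exocyclic C7=O), the mode used in the biosynthesis of orsellinic acid, and no stereocentre is formed. The step needs acylation at O4 of 7 and not at O2, which the hydrogen bond of the 2-OH to the benzyl ester carbonyl should secure. It also needs carbon–carbon closure to outrun acyl substitution at the aryl ester (lactonization or C6-to-C1 Claisen closure, both with loss of 7), for which a weak amine base at low temperature in a non-nucleophilic solvent is chosen, conditions under which alkyl triketo esters give the aldol product. Excess 7 and slow addition of 5 should keep the ketene from adding to the enols of its own chain.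

**Step 5**
Reactants: 11 5-methylpyrogallol (5-methylbenzene-1,2,3-triol)
Product: 12 6-methyl-2,2-diphenyl-1,3-benzodioxol-4-ol
Conditions: Ph2CCl2, K2CO3, MeCN, N2, rt to 60 °C
Reagents that add atoms: dichlorodiphenylmethane ClC(Cl)(c1ccccc1)c1ccccc1
Why: Double O-alkylation (ketalization) can close the five-membered dioxole only across vicinal hydroxyls, and both vicinal pairs of the symmetric triol are equivalent, so one mono-phenol should result.

**Step 6**
Reactants: 12 6-methyl-2,2-diphenyl-1,3-benzodioxol-4-ol
Product: 14 4-hydroxy-6-methyl-2,2-diphenyl-1,3-benzodioxole-5-carbaldehyde, via hydroxymethyl phenol 13 (not isolated)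
Conditions: MgCl2, Et3N, (CH2O)n, MeCN, reflux; 1 M HCl work-up
Reagents that add atoms: formaldehyde (as paraformaldehyde) C=O
Why: Casnati–Skattebøl ortho-formylation: the magnesium phenoxide delivers formaldehyde to the only free ortho position (C5), and the benzylic alkoxide is oxidized by hydride transfer to a second formaldehyde.

**Step 7**
Reactants: 14 4-hydroxy-6-methyl-2,2-diphenyl-1,3-benzodioxole-5-carbaldehyde
Product: 15 4-methoxy-6-methyl-2,2-diphenyl-1,3-benzodioxole-5-carbaldehyde
Conditions: MeI, K2CO3, DMF, rt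
Reagents that add atoms: iodomethane CI
Why: Williamson O-methylation of the only free phenol, which fixes the methoxy group at C2 of ring A.

**Step 8**
Reactants: 15 4-methoxy-6-methyl-2,2-diphenyl-1,3-benzodioxole-5-carbaldehyde
Product: 16 4-methoxy-6-methyl-2,2-diphenyl-1,3-benzodioxole-5-carboxylic acid
Conditions: NaClO2, NaH2PO4, 2-methyl-2-butene (excess), t-BuOH/THF/H2O, 0 °C to rt
Reagents that add atoms: sodium chlorite [Na+].[O-]Cl=O
Why: Pinnick oxidation of the aldehyde under buffered conditions that the ketal tolerates, the alkene scavenging hypochlorous acid before it can chlorinate the electron-rich ring.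

**Step 9**
Reactants: 16 4-methoxy-6-methyl-2,2-diphenyl-1,3-benzodioxole-5-carboxylic acid; 10 benzyl lecanorate
Product: 18 benzyl 2-hydroxy-4-{[2-hydroxy-4-({4-methoxy-6-methyl-2,2-diphenyl-1,3-benzodioxole-5-carbonyl}oxy)-6-methylbenzoyl]oxy}-6-methylbenzoate, via acid chloride 17 (not isolated)
Conditions: (COCl)2, DMF (cat.), CH2Cl2, 0 °C to rt, evaporate; then 10, Et3N, DMAP (cat.), CH2Cl2, 0 °C to rt
Reagents that add atoms: none
Why: DMAP-catalysed esterification of an acyl chloride with a phenol; the 4-OH of ring B is the only phenol of 10 not hydrogen-bonded to an ortho carbonyl and the most acidic one, so it should be acylated selectively as in classical depside couplings.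

**Step 10**
Reactants: 18 protected tridepside
Product: 19 4-{[4-({3,4-dihydroxy-2-methoxy-6-methylbenzoyl}oxy)-2-hydroxy-6-methylbenzoyl]oxy}-2-hydroxy-6-methylbenzoic acid (target)
Conditions: H2 (1 atm), Pd/C, EtOAc/THF, rt
Reagents that add atoms: none
Why: Hydrogenolysis cleaves the benzylic C–O bonds of the benzyl ester and of the diphenylmethylene ketal, while the two aryl ester (depside) bonds are inert under neutral hydrogenation.

**Compound list**
1 | 2,2,6-trimethyl-4H-1,3-dioxin-4-one | CC1=CC(=O)OC(C)(C)O1 | starting material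
2 | lithium dienolate of 1 (lithium 2,2-dimethyl-6-methylidene-6H-1,3-dioxin-4-olate) | [Li+].[O-]C1=CC(=C)OC(C)(C)O1 | intermediate
3 | 2,2-dimethyl-6-(2-oxopropyl)-4H-1,3-dioxin-4-one | CC(=O)CC1=CC(=O)OC(C)(C)O1 | intermediate
4 | dilithium dienolate of 3 | [Li+].[Li+].C=C([O-])C=C1C=C([O-])OC(C)(C)O1 | intermediate
5 | 6-(2,4-dioxopentyl)-2,2-dimethyl-4H-1,3-dioxin-4-one | CC(=O)CC(=O)CC1=CC(=O)OC(C)(C)O1 | intermediate
6 | orsellinic acid (2,4-dihydroxy-6-methylbenzoic acid) | Cc1cc(O)cc(O)c1C(=O)O | starting material
7 | benzyl orsellinate (benzyl 2,4-dihydroxy-6-methylbenzoate) | Cc1cc(O)cc(O)c1C(=O)OCc1ccccc1 | intermediate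
8 | 3,5,7-trioxooct-1-en-1-one (acylketene) | CC(=O)CC(=O)CC(=O)C=C=O | intermediate
9 | 4-(benzyloxycarbonyl)-3-hydroxy-5-methylphenyl 3,5,7-trioxooctanoate | CC(=O)CC(=O)CC(=O)CC(=O)Oc1cc(C)c(C(=O)OCc2ccccc2)c(O)c1 | intermediate
10 | benzyl lecanorate (benzyl 4-[(2,4-dihydroxy-6-methylbenzoyl)oxy]-2-hydroxy-6-methylbenzoate) | Cc1cc(O)cc(O)c1C(=O)Oc1cc(C)c(C(=O)OCc2ccccc2)c(O)c1 | intermediate
11 | 5-methylpyrogallol (5-methylbenzene-1,2,3-triol) | Cc1cc(O)c(O)c(O)c1 | starting material
12 | 6-methyl-2,2-diphenyl-1,3-benzodioxol-4-ol | Cc1cc(O)c2OC(c3ccccc3)(c3ccccc3)Oc2c1 | intermediate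
13 | 5-(hydroxymethyl)-6-methyl-2,2-diphenyl-1,3-benzodioxol-4-ol | Cc1cc2OC(c3ccccc3)(c3ccccc3)Oc2c(O)c1CO | intermediate
14 | 4-hydroxy-6-methyl-2,2-diphenyl-1,3-benzodioxole-5-carbaldehyde | Cc1cc2OC(c3ccccc3)(c3ccccc3)Oc2c(O)c1C=O | intermediate
15 | 4-methoxy-6-methyl-2,2-diphenyl-1,3-benzodioxole-5-carbaldehyde | COc1c(C=O)c(C)cc2OC(c3ccccc3)(c3ccccc3)Oc12 | intermediate
16 | 4-methoxy-6-methyl-2,2-diphenyl-1,3-benzodioxole-5-carboxylic acid | COc1c(C(=O)O)c(C)cc2OC(c3ccccc3)(c3ccccc3)Oc12 | intermediate
17 | 4-methoxy-6-methyl-2,2-diphenyl-1,3-benzodioxole-5-carbonyl chloride | COc1c(C(Cl)=O)c(C)cc2OC(c3ccccc3)(c3ccccc3)Oc12 | intermediate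
18 | benzyl 2-hydroxy-4-{[2-hydroxy-4-({4-methoxy-6-methyl-2,2-diphenyl-1,3-benzodioxole-5-carbonyl}oxy)-6-methylbenzoyl]oxy}-6-methylbenzoate | COc1c(C(=O)Oc4cc(C)c(C(=O)Oc5cc(C)c(C(=O)OCc6ccccc6)c(O)c5)c(O)c4)c(C)cc2OC(c3ccccc3)(c3ccccc3)Oc12 | intermediate
19 | 4-{[4-({3,4-dihydroxy-2-methoxy-6-methylbenzoyl}oxy)-2-hydroxy-6-methylbenzoyl]oxy}-2-hydroxy-6-methylbenzoic acid | COc1c(O)c(O)cc(C)c1C(=O)Oc1cc(C)c(C(=O)Oc2cc(C)c(C(=O)O)c(O)c2)c(O)c1 | target

**Totals**
Total step count: 10. Longest linear sequence: 6 steps (steps 5, 6, 7, 8, 9, 10).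

**Steps most likely to fail**

Step 4 (Proposed new method). Acyl substitution at the aryl ester of the triketo chain (lactonization or Claisen closure with loss of the phenol), or capture of the ketene by its own enols, may outrun the aldol aromatization. The fallback takes ring B from orsellinic acid by classical acyl-protected depside coupling; it sets out from 6 and 7 and comes back at 10. Compound 6 would be acetylated (Ac2O, pyridine, DMAP, then aqueous work-up) to 2,4-diacetoxy-6-methylbenzoic acid F1. This would be converted with (COCl)2 and catalytic DMF into 2,4-diacetoxy-6-methylbenzoyl chloride F2 and coupled with 7 (pyridine, CH2Cl2) to benzyl 4-[(2,4-diacetoxy-6-methylbenzoyl)oxy]-2-hydroxy-6-methylbenzoate F3. Cold aqueous ammonia in THF should then remove the two aryl acetates and leave the di-ortho-substituted depside benzoate, giving 10.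

Step 9. Acylation may spread over the hydrogen-bonded phenols of 10, or the existing depside ester may be transacylated under the basic conditions needed for the hindered acyl chloride. The fallback reverses the order of ester formation, so that the hindered acyl chloride meets a monocyclic phenol and the ring B to ring C ester is made last by carbodiimide coupling; it sets out from 16 (through 17) and 6 and comes back at 18. Compound 6 would be converted with allyl bromide and KHCO3 in DMF into allyl 2,4-dihydroxy-6-methylbenzoate F4. An excess of F4 would be acylated with 17 (Et3N, catalytic DMAP) to give allyl 2-hydroxy-4-[(4-methoxy-6-methyl-2,2-diphenyl-1,3-benzodioxole-5-carbonyl)oxy]-6-methylbenzoate F5. Deallylation with Pd(PPh3)4 and morpholine in THF should give 2-hydroxy-4-[(4-methoxy-6-methyl-2,2-diphenyl-1,3-benzodioxole-5-carbonyl)oxy]-6-methylbenzoic acid F6. Coupling of F6 with 7 (DCC, catalytic DMAP, CH2Cl2) would give 18.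

Step 2. Acylation of the dilithium dienolate may be incomplete or occur at the internal carbon or at oxygen, and proton transfer from the acidic product may quench the dianion. The fallback builds the second acetyl unit by magnesium-mediated C-acylation of a β-keto allyl ester followed by decarboxylation; it sets out from 1 (through 2) and comes back at 5. Dienolate 2 would be acylated with allyl 3-chloro-3-oxopropanoate to give allyl 4-(2,2-dimethyl-4-oxo-4H-1,3-dioxin-6-yl)-3-oxobutanoate F7. C-acetylation of F7 (MgCl2, pyridine, AcCl, CH2Cl2) would give allyl 2-acetyl-4-(2,2-dimethyl-4-oxo-4H-1,3-dioxin-6-yl)-3-oxobutanoate F8. Treatment of F8 with Pd(PPh3)4 and morpholine in THF should remove the allyl group and decarboxylate to 5.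

**Further compounds**
F1 | step 4 | 2,4-diacetoxy-6-methylbenzoic acid | CC(=O)Oc1cc(C)c(C(=O)O)c(OC(C)=O)c1
F2 | step 4 | 2,4-diacetoxy-6-methylbenzoyl chloride | CC(=O)Oc1cc(C)c(C(Cl)=O)c(OC(C)=O)c1
F3 | step 4 | benzyl 4-[(2,4-diacetoxy-6-methylbenzoyl)oxy]-2-hydroxy-6-methylbenzoate | CC(=O)Oc1cc(C)c(C(=O)Oc2cc(C)c(C(=O)OCc3ccccc3)c(O)c2)c(OC(C)=O)c1
F4 | step 9 | allyl 2,4-dihydroxy-6-methylbenzoate | C=CCOC(=O)c1c(C)cc(O)cc1O
F5 | step 9 | allyl 2-hydroxy-4-[(4-methoxy-6-methyl-2,2-diphenyl-1,3-benzodioxole-5-carbonyl)oxy]-6-methylbenzoate | COc1c(C(=O)Oc4cc(C)c(C(=O)OCC=C)c(O)c4)c(C)cc2OC(c3ccccc3)(c3ccccc3)Oc12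
F6 | step 9 | 2-hydroxy-4-[(4-methoxy-6-methyl-2,2-diphenyl-1,3-benzodioxole-5-carbonyl)oxy]-6-methylbenzoic acid | COc1c(C(=O)Oc4cc(C)c(C(=O)O)c(O)c4)c(C)cc2OC(c3ccccc3)(c3ccccc3)Oc12
F7 | step 2 | allyl 4-(2,2-dimethyl-4-oxo-4H-1,3-dioxin-6-yl)-3-oxobutanoate | C=CCOC(=O)CC(=O)CC1=CC(=O)OC(C)(C)O1
F8 | step 2 | allyl 2-acetyl-4-(2,2-dimethyl-4-oxo-4H-1,3-dioxin-6-yl)-3-oxobutanoate | C=CCOC(=O)C(C(C)=O)C(=O)CC1=CC(=O)OC(C)(C)O1
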